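**Plan**
- Chain numbered C1 (ester C=O) to C20 (CHBr). The retrosynthesis cuts C10–C11 (sp–sp2 coupling), then C6–C7 of the oxolane after adding back a C6=C7 alkene (ring-closing metathesis), then the C5–O ether bond (allylic etherification); the side chain is cut at C17=C18 (Wittig).
- The only ring (O, C5, C6, C7, C8) has both stereocentres on the carbons flanking oxygen, so a bis-allylic ether with a vinyl group on C5 and on C8 closes to the 2,5-dihydrofuran at C6–C7.
- Forward: a C1–C7 allyl carbonate (from methyl hex-5-enoate and acrolein) and an (S)-alkynyl vinyl carbinol (C8–C10 plus a vinyl group) are joined at O–C5. The ring is then closed, the ring alkene saturated, the alkyne unmasked and coupled with a C11–C20 bromo-iodo-triene.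
- Stereochemistry: C8 (S) from lipase resolution of the carbinol and C5 (R) from the chiral iridium catalyst, which together give the trans ring. C11=C12 (E) and C19=C20 (E) come from hydrozirconation–halogenation, C17=C18 (Z) from a salt-free Wittig reaction.

Key step: step 7

Assumption: the facial preference of the iridium–phosphoramidite catalyst and the enantiomer preference of the lipase are taken from their usual behaviour with alkyl-substituted allyl carbonates and alkynyl vinyl carbinols; should either prove opposite, the antipodal ligand, or the acetate fraction after methanolysis, is used instead.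

**Route**

Step 1
Reactants: 1 methyl hex-5-enoate; 2 acrolein
Product: 3 methyl (E)-7-oxohept-5-enoate
Conditions: 2 (3 equiv), [1,3-bis(2,4,6-trimethylphenyl)imidazolidin-2-ylidene]Cl2Ru=CH(C6H4-2-OiPr) (second-generation Hoveyda–Grubbs catalyst, 2.5 mol%), CH2Cl2, 40 °C
Reagents that add atoms: none
Why: Olefin cross-metathesis of a terminal alkene with an electron-poor enal favours the hetero-coupled product and, being reversible, should settle on the (E)-enal with loss of ethylene.

Step 2
Reactants: 3 methyl (E)-7-oxohept-5-enoate
Product: 4 methyl (E)-7-hydroxyhept-5-enoate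
Conditions: NaBH4, CeCl3·7H2O, MeOH, −78 → 0 °C
Reagents that add atoms: none
Why: Luche reduction delivers hydride 1,2 to the enal carbonyl only, leaving the saturated methyl ester and the alkene geometry untouched.

Step 3
Reactants: 4 methyl (E)-7-hydroxyhept-5-enoate
Product: 5 methyl (E)-7-[(tert-butoxycarbonyl)oxy]hept-5-enoate
Conditions: Boc2O (1.3 equiv), DMAP (10 mol%), CH2Cl2, 0 °C → rt
Reagents that add atoms: di-tert-butyl dicarbonate, CC(C)(C)OC(=O)OC(=O)OC(C)(C)C
Why: DMAP-catalysed acyl transfer converts the primary allylic alcohol into its tert-butyl carbonate, a leaving group whose tert-butoxide by-product is too hindered to compete as a nucleophile in step 6.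

Step 4
Reactants: 6 (triisopropylsilyl)acetylene; 2 acrolein
Product: 8 rac-5-(triisopropylsilyl)pent-1-en-4-yn-3-ol, via lithium (triisopropylsilyl)acetylide 7 (not isolated)
Conditions: n-BuLi, THF, −78 °C; then 2, −78 °C; aq NH4Cl
Reagents that add atoms: none
Why: Addition of a hard lithium acetylide to an enal at low temperature is a 1,2-carbonyl addition and gives the racemic alkynyl vinyl carbinol.

Step 5
Reactants: 8 rac-5-(triisopropylsilyl)pent-1-en-4-yn-3-ol
Product: 9 (S)-5-(triisopropylsilyl)pent-1-en-4-yn-3-ol
Conditions: Pseudomonas fluorescens lipase (Amano AK), vinyl acetate, hexane, 4 Å molecular sieves, 30 °C, stopped just past half conversion; chromatography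
Reagents that add atoms: none
Why: Lipase-catalysed kinetic resolution by irreversible transesterification should acylate the (R)-alcohol faster (silylalkynyl as the large, vinyl as the medium substituent), so the recovered alcohol is (S) and the C8 configuration is fixed here by the enzyme.

Step 6
Reactants: 9 (S)-5-(triisopropylsilyl)pent-1-en-4-yn-3-ol; 5 methyl (E)-7-[(tert-butoxycarbonyl)oxy]hept-5-enoate
Product: 12 methyl (5R)-5-{[(3S)-5-(triisopropylsilyl)pent-1-en-4-yn-3-yl]oxy}hept-6-enoate, via lithium alkoxide 10 (not isolated), via copper alkoxide 11 (not isolated)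
Conditions: 9 (1.5 equiv, surplus recovered), n-BuLi, THF, 0 °C; CuI, rt; then 5, [Ir(cod)Cl]2 (2 mol%), (Sa,S,S)-O,O'-(1,1'-binaphthalene-2,2'-diyl) N,N-bis(1-phenylethyl)phosphoramidite (4 mol%), THF, rt
Reagents that add atoms: none
Why: Iridium-catalysed asymmetric allylic etherification, in which the cyclometalated iridium–phosphoramidite catalyst ionises the linear (E)-carbonate to an allyl complex and the soft copper alkoxide attacks the substituted terminus anti to the metal; the (Sa,S,S) ligand is expected to deliver oxygen to the Re face of C5 and set (5R) under catalyst control, while C8 keeps its configuration because its C–O bond is never broken.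

Step 7
Reactants: 12 methyl (5R)-5-{[(3S)-5-(triisopropylsilyl)pent-1-en-4-yn-3-yl]oxy}hept-6-enoate
Product: 13 methyl 4-[(2R,5S)-5-[(triisopropylsilyl)ethynyl]-2,5-dihydrofuran-2-yl]butanoate
Conditions: [1,3-bis(2,4,6-trimethylphenyl)imidazolidin-2-ylidene](PCy3)Cl2Ru=CHPh (second-generation Grubbs catalyst, 5 mol%), CH2Cl2 (0.01 M), 40 °C
Reagents that add atoms: none
Why: The ruthenium benzylidene exchanges onto one of the two monosubstituted vinyl groups, and the new alkylidene undergoes intramolecular [2+2] cycloaddition with the second vinyl group followed by retro-[2+2] of the ruthenacyclobutane, which releases the dihydrofuran and a methylidene that turns over with loss of ethylene. The closest known reaction type is ring-closing olefin metathesis of bis-allylic ethers to 2,5-dihydrofurans. The five-membered ring (O, C5, C6, C7, C8) is closed by forming the endocyclic C6=C7 bond from a 1,6-diene, driven by the escape of ethylene. No stereocentre is created: C5 (R, step 6) and C8 (S, step 5) lie outside the reacting carbons and are carried through unchanged, so the trans-2,5 relationship is inherited and the ring alkene is necessarily cis. The step needs diene closure to win over enyne metathesis and over intermolecular metathesis; the internal triisopropylsilyl-capped alkyne is too hindered to engage the alkylidene, both alkenes are unhindered vinyl groups, and high dilution favours the intramolecular path.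

Step 8
Reactants: 13 methyl 4-[(2R,5S)-5-[(triisopropylsilyl)ethynyl]-2,5-dihydrofuran-2-yl]butanoate
Product: 14 methyl 4-[(2R,5S)-5-[(triisopropylsilyl)ethynyl]oxolan-2-yl]butanoate
Conditions: TsNHNH2 (excess, portionwise), NaOAc, DME/H2O, 85 °C
Reagents that add atoms: none
Why: Diimide reduction transfers H2 in a concerted syn fashion to the unhindered cis ring alkene, while the silyl-shielded triple bond and the ester should be left alone and no hydrogenolysis of the allylic and propargylic C–O bonds can occur as it might over a metal surface.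

Step 9
Reactants: 14 methyl 4-[(2R,5S)-5-[(triisopropylsilyl)ethynyl]oxolan-2-yl]butanoate
Product: 15 methyl 4-[(2R,5S)-5-ethynyloxolan-2-yl]butanoate
Conditions: Bu4NF (1.1 equiv), THF, 0 °C
Reagents that add atoms: none
Why: Fluoride-mediated protodesilylation cleaves the C(sp)–Si bond selectively at low temperature, leaving the methyl ester and both ring stereocentres unaffected.

Step 10
Reactants: 16 hept-6-yn-1-ol
Product: 18 (E)-7-iodohept-6-en-1-ol, via alkenylzirconocene chloride 17 (not isolated)
Conditions: Cp2Zr(H)Cl (2.2 equiv), THF, rt; then I2, 0 °C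
Reagents that add atoms: iodine, [I][I]
Why: Hydrozirconation–iodination adds Zr–H syn across the terminal alkyne with zirconium on the terminal carbon (one equivalent being consumed by the hydroxyl group), and iodinolysis with retention gives the (E)-vinyl iodide that becomes C11=C12.

Step 11
Reactants: 18 (E)-7-iodohept-6-en-1-ol
Product: 19 (E)-1,7-diiodohept-1-ene
Conditions: I2, PPh3, imidazole, CH2Cl2, 0 °C → rt
Reagents that add atoms: iodine, [I][I]
Why: Appel-type iodination converts the primary alcohol through its alkoxyphosphonium salt into the iodide by SN2 displacement, the vinyl iodide being inert.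

Step 12
Reactants: 19 (E)-1,7-diiodohept-1-ene
Product: 20 [(E)-7-iodohept-6-en-1-yl]triphenylphosphonium iodide
Conditions: PPh3, MeCN, 80 °C
Reagents that add atoms: triphenylphosphine, c1ccc(cc1)P(c1ccccc1)c1ccccc1
Why: Quaternisation of triphenylphosphine by SN2 attack occurs only at the primary alkyl iodide, since the sp2 C–I bond does not react without a metal catalyst.

Step 13
Reactants: 21 3,3-diethoxyprop-1-yne
Product: 23 (E)-1-bromo-3,3-diethoxyprop-1-ene, via alkenylzirconocene chloride 22 (not isolated)
Conditions: Cp2Zr(H)Cl (1.1 equiv), CH2Cl2, rt; then NBS, 0 °C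
Reagents that add atoms: N-bromosuccinimide, O=C1CCC(=O)N1Br
Why: Hydrozirconation–bromination gives the terminal (E)-alkenylzirconium species by syn addition, and brominolysis with retention sets the (E)-bromoalkene that becomes C19=C20.

Step 14
Reactants: 23 (E)-1-bromo-3,3-diethoxyprop-1-ene
Product: 24 (E)-3-bromoprop-2-enal
Conditions: aq HCO2H, pentane, 0 °C → rt; extracted, dried and used at once as a solution
Reagents that add atoms: water, O
Why: Acid-catalysed acetal hydrolysis unmasks the aldehyde without touching the vinyl bromide, and the (E)-geometry is also the thermodynamically preferred one.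

Step 15
Reactants: 20 [(E)-7-iodohept-6-en-1-yl]triphenylphosphonium iodide; 24 (E)-3-bromoprop-2-enal
Product: 26 (1E,3Z,9E)-1-bromo-10-iododeca-1,3,9-triene, via phosphorus ylide 25 (not isolated)
Conditions: NaN(SiMe3)2 (1.0 equiv), THF, −78 °C; then 24, −78 °C → rt
Reagents that add atoms: none
Why: Wittig olefination with a non-stabilised ylide under lithium-free conditions proceeds through the kinetically favoured cis-oxaphosphetane and should give the (Z)-alkene at C17=C18, while both halogen-bearing (E)-alkenes are spectators at this temperature.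

Step 16
Reactants: 15 methyl 4-[(2R,5S)-5-ethynyloxolan-2-yl]butanoate; 26 (1E,3Z,9E)-1-bromo-10-iododeca-1,3,9-triene
Product: 27 methyl 4-[(2R,5S)-5-[(3E,9Z,11E)-12-bromododeca-3,9,11-trien-1-yn-1-yl]oxolan-2-yl]butanoate
Conditions: Pd(PPh3)4 (5 mol%), CuI (10 mol%), i-Pr2NH, THF (degassed), 0 °C → rt, dark
Reagents that add atoms: none
Why: Sonogashira coupling forms C10–C11 with retention of alkene geometry, because oxidative addition of zerovalent palladium into the C–I bond is much faster than into the C–Br bond of the bromodiene at or below room temperature.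

**Compound list**

1 | methyl hex-5-enoate | C=CCCCC(=O)OC | starting material
2 | acrolein | C=CC=O | starting material
3 | methyl (E)-7-oxohept-5-enoate | COC(=O)CCC/C=C/C=O | intermediate
4 | methyl (E)-7-hydroxyhept-5-enoate | COC(=O)CCC/C=C/CO | intermediate
5 | methyl (E)-7-[(tert-butoxycarbonyl)oxy]hept-5-enoate | COC(=O)CCC/C=C/COC(=O)OC(C)(C)C | intermediate
6 | (triisopropylsilyl)acetylene | C#C[Si](C(C)C)(C(C)C)C(C)C | starting material
7 | lithium (triisopropylsilyl)acetylide (not isolated) | [Li]C#C[Si](C(C)C)(C(C)C)C(C)C | intermediate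
8 | rac-5-(triisopropylsilyl)pent-1-en-4-yn-3-ol | C=CC(O)C#C[Si](C(C)C)(C(C)C)C(C)C | intermediate
9 | (S)-5-(triisopropylsilyl)pent-1-en-4-yn-3-ol | O[C@@H](C=C)C#C[Si](C(C)C)(C(C)C)C(C)C | intermediate
10 | lithium (3S)-5-(triisopropylsilyl)pent-1-en-4-yn-3-olate (not isolated) | [Li]O[C@@H](C=C)C#C[Si](C(C)C)(C(C)C)C(C)C | intermediate
11 | copper (3S)-5-(triisopropylsilyl)pent-1-en-4-yn-3-olate, CuOR (not isolated) | [Cu]O[C@@H](C=C)C#C[Si](C(C)C)(C(C)C)C(C)C | intermediate
12 | methyl (5R)-5-{[(3S)-5-(triisopropylsilyl)pent-1-en-4-yn-3-yl]oxy}hept-6-enoate | COC(=O)CCC[C@H](C=C)O[C@@H](C=C)C#C[Si](C(C)C)(C(C)C)C(C)C | intermediate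
13 | methyl 4-[(2R,5S)-5-[(triisopropylsilyl)ethynyl]-2,5-dihydrofuran-2-yl]butanoate | COC(=O)CCC[C@@H]1C=C[C@@H](C#C[Si](C(C)C)(C(C)C)C(C)C)O1 | intermediate
14 | methyl 4-[(2R,5S)-5-[(triisopropylsilyl)ethynyl]oxolan-2-yl]butanoate | COC(=O)CCC[C@@H]1CC[C@@H](C#C[Si](C(C)C)(C(C)C)C(C)C)O1 | intermediate
15 | methyl 4-[(2R,5S)-5-ethynyloxolan-2-yl]butanoate | COC(=O)CCC[C@@H]1CC[C@@H](C#C)O1 | intermediate
16 | hept-6-yn-1-ol | C#CCCCCCO | starting material
17 | (E)-alkenylzirconocene chloride from 16, hydroxyl carried as its zirconocene chloride alkoxide (not isolated; cyclopentadienyl drawn sigma-bonded) | Cl[Zr](C1C=CC=C1)(C1C=CC=C1)/C=C/CCCCCO[Zr](Cl)(C1C=CC=C1)C1C=CC=C1 | intermediate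
18 | (E)-7-iodohept-6-en-1-ol | OCCCCC/C=C/I | intermediate
19 | (E)-1,7-diiodohept-1-ene | ICCCCC/C=C/I | intermediate
20 | [(E)-7-iodohept-6-en-1-yl]triphenylphosphonium iodide | [I-].I/C=C/CCCCC[P+](c1ccccc1)(c1ccccc1)c1ccccc1 | intermediate
21 | 3,3-diethoxyprop-1-yne | C#CC(OCC)OCC | starting material
22 | [(E)-3,3-diethoxyprop-1-en-1-yl]zirconocene chloride (not isolated; cyclopentadienyl drawn sigma-bonded) | Cl[Zr](C1C=CC=C1)(C1C=CC=C1)/C=C/C(OCC)OCC | intermediate
23 | (E)-1-bromo-3,3-diethoxyprop-1-ene | Br/C=C/C(OCC)OCC | intermediate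
24 | (E)-3-bromoprop-2-enal | Br/C=C/C=O | intermediate
25 | [(E)-7-iodohept-6-en-1-ylidene]triphenylphosphorane (not isolated) | I/C=C/CCCCC=P(c1ccccc1)(c1ccccc1)c1ccccc1 | intermediate
26 | (1E,3Z,9E)-1-bromo-10-iododeca-1,3,9-triene | I/C=C/CCCC/C=C\C=C\Br | intermediate
27 | methyl 4-[(2R,5S)-5-[(3E,9Z,11E)-12-bromododeca-3,9,11-trien-1-yn-1-yl]oxolan-2-yl]butanoate (CNP0231094.1) | COC(=O)CCC[C@@H]1CC[C@@H](C#C/C=C/CCCC/C=C\C=C\Br)O1 | target

**Step count**

Total steps: 16. Longest linear sequence: 8 steps (1, 2, 3, 6, 7, 8, 9, 16).

**Steps most likely to fail**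

Step 6. The alkoxide may attack with incomplete branched-to-linear or facial control, or the hindered propargylic alkoxide may turn over slowly, giving the linear ether or the (5S) diastereomer. The fallback replaces catalyst control by a stereospecific substitution. It sets out from alcohol 9 (used again as copper alkoxide 11) and returns at 12. Commercial methyl 5-oxopentanoate is treated with vinylmagnesium bromide at −78 °C and quenched cold with acid, so that the hydroxy ester does not close to the δ-lactone, giving racemic methyl 5-hydroxyhept-6-enoate F1. Lipase resolution with vinyl acetate, in which the (S)-alcohol should be acylated, leaves methyl (R)-5-hydroxyhept-6-enoate F2. Boc2O and DMAP convert it into methyl (R)-5-[(tert-butoxycarbonyl)oxy]hept-6-enoate F3. Rhodium-catalysed allylic etherification of F3 with 11 (RhCl(PPh3)3 modified with P(OMe)3, THF, 0 °C → rt) proceeds with net retention by double inversion and gives 12 with (5R) fixed by the substrate.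

Step 8. Diimide may also add to the silyl-capped triple bond, or the ring alkene may be reduced so slowly that the reagent is spent by disproportionation. The fallback masks the alkyne; it sets out from 13 and returns at 14. Co2(CO)8 in CH2Cl2 at rt gives the hexacarbonyldicobalt complex of 13 F4, in which the triple bond no longer behaves as an alkyne. Diimide generated at rt from 2-nitrobenzenesulfonylhydrazide and Et3N (or H2 over RhCl(PPh3)3) then reduces only the ring alkene to give the hexacarbonyldicobalt complex of 14 F5. Oxidative decomplexation with (NH4)2Ce(NO3)6 in acetone at 0 °C releases 14.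

Step 15. The volatile β-bromo enal may decompose or polymerise before it is trapped, the ylide may add in a conjugate addition–elimination sense at the C–Br carbon, or the Z-selectivity at C17=C18 may erode. The fallback replaces the bromo enal by a stable stannyl enal and installs bromine afterwards; it sets out from 20 (through ylide 25) and returns at 26. Radical hydrostannation of prop-2-yn-1-ol (Bu3SnH, AIBN, 80 °C) and separation of isomers gives (E)-3-(tributylstannyl)prop-2-en-1-ol F6. MnO2 in CH2Cl2 oxidises it to (E)-3-(tributylstannyl)prop-2-enal F7. Wittig reaction of 25 with F7 under the conditions of step 15 should give tributyl[(1E,3Z,9E)-10-iododeca-1,3,9-trien-1-yl]stannane F8. Bromodestannylation with NBS in THF at 0 °C, with retention of geometry, then gives 26.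

**Further compounds**

F1 | step 6 | methyl 5-hydroxyhept-6-enoate (racemic) | COC(=O)CCCC(O)C=C
F2 | step 6 | methyl (R)-5-hydroxyhept-6-enoate | COC(=O)CCC[C@H](C=C)O
F3 | step 6 | methyl (R)-5-[(tert-butoxycarbonyl)oxy]hept-6-enoate | COC(=O)CCC[C@H](C=C)OC(=O)OC(C)(C)C
F4 | step 8 | hexacarbonyldicobalt complex of 13 | COC(=O)CCC[C@@H]1C=C[C@@H](C23[Co]4(=C=O)(=C=O)(=C=O)[Co]2(=C=O)(=C=O)(=C=O)C34[Si](C(C)C)(C(C)C)C(C)C)O1
F5 | step 8 | hexacarbonyldicobalt complex of 14 | COC(=O)CCC[C@@H]1CC[C@@H](C23[Co]4(=C=O)(=C=O)(=C=O)[Co]2(=C=O)(=C=O)(=C=O)C34[Si](C(C)C)(C(C)C)C(C)C)O1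
F6 | step 15 | (E)-3-(tributylstannyl)prop-2-en-1-ol | CCCC[Sn](CCCC)(CCCC)/C=C/CO
F7 | step 15 | (E)-3-(tributylstannyl)prop-2-enal | CCCC[Sn](CCCC)(CCCC)/C=C/C=O
F8 | step 15 | tributyl[(1E,3Z,9E)-10-iododeca-1,3,9-trien-1-yl]stannane | CCCC[Sn](CCCC)(CCCC)/C=C/C=C\CCCC/C=C/I
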